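The central dihydropyran (ring D: ether O, O-bearing methine Cb, ring-fusion methine Ca, side-chain methine Cc, C3 and C4 of quinolone B) is read as the adduct of a formyl group with a 1-oxygenated diene whose C=C(O) end is the C3=C4 enol-ether bond of quinolone B. An aldehyde on C3 of quinolone A, tethered through its C4–O–CMe2 ether to an E-vinyl group on C3 of 4-methoxyquinolone B, should undergo a catalytic enantioselective intramolecular oxa-Diels–Alder reaction that forms Ca–Cb and O–C4(B), closes both pyrans and sets the cis ring fusion. The methoxy ketal is then ionised and the side chain added as a methallyl nucleophile at Cc, and hydration finishes the synthesis.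

Key step: step 5

Labels: quinolone A carries the dimethylpyran (ring C); quinolone B carries the side-chain methine. Ca is the ring-fusion CH bound to CMe2, Cb the ring-fusion CH bound to the ether oxygen and to C3 of quinolone A, Cc the CH bearing CH2C(CH3)2OH. The target is Ca R, Cb S, Cc R: the two ring-fusion hydrogens are cis, and the Cc hydrogen is trans to the Ca hydrogen.

Assumptions: 4-methoxy-1-methylquinolin-2(1H)-one is taken as purchasable. The sense of induction of the chromium catalyst cannot be assigned in advance for this intramolecular case; a first run settles the choice between the two mirror-image ligand series.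

Step 1
Reactants: 1 4-hydroxy-1-methylquinolin-2(1H)-one
Product: 3 4-chloro-1-methyl-2-oxo-1,2-dihydroquinoline-3-carbaldehyde, via iminium chloride 2 (not isolated)
Conditions: POCl3, DMF, 0 to 60 °C; then ice-water
Reagents that add atoms: N,N-dimethylformamide CN(C)C=O; phosphoryl chloride O=P(Cl)(Cl)Cl; water O
Why: Vilsmeier–Haack reaction, in which the chloromethylideneiminium salt formylates the enol-type C3, the vinylogous-acid hydroxyl at C4 is exchanged for chloride, and water hydrolyses the C3 iminium group to the aldehyde.

Step 2
Reactants: 4 4-methoxy-1-methylquinolin-2(1H)-one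
Product: 5 3-iodo-4-methoxy-1-methylquinolin-2(1H)-one
Conditions: NIS, TFA (cat.), MeCN, 23 °C
Reagents that add atoms: N-iodosuccinimide O=C1CCC(=O)N1I
Why: Electrophilic iodination at C3, the beta carbon of the C4 enol ether and the only strongly nucleophilic position of the pyridone ring.

Step 3
Reactants: 5 3-iodo-4-methoxy-1-methylquinolin-2(1H)-one; 6 2-methylbut-3-en-2-ol
Product: 7 (E)-3-(3-hydroxy-3-methylbut-1-en-1-yl)-4-methoxy-1-methylquinolin-2(1H)-one
Conditions: Pd(OAc)2 (5 mol %), Bu4NCl, NaHCO3, DMF, 70 °C
Reagents that add atoms: none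
Why: Mizoroki–Heck reaction under ligand-free phase-transfer conditions; the arylpalladium species adds to the terminal alkene carbon and syn beta-hydride elimination should give the E alkene only, because the carbinol carbon has no hydrogen.

Step 4
Reactants: 7 (E)-3-(3-hydroxy-3-methylbut-1-en-1-yl)-4-methoxy-1-methylquinolin-2(1H)-one; 3 4-chloro-1-methyl-2-oxo-1,2-dihydroquinoline-3-carbaldehyde
Product: 9 4-{[(E)-4-(4-methoxy-1-methyl-2-oxo-1,2-dihydroquinolin-3-yl)-2-methylbut-3-en-2-yl]oxy}-1-methyl-2-oxo-1,2-dihydroquinoline-3-carbaldehyde, via sodium alkoxide 8 (not isolated)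
Conditions: NaH, THF, 0 °C; then 3, 0 to 23 °C; pH 7 work-up
Reagents that add atoms: none
Why: Addition–elimination (vinylogous acyl substitution of SNAr type) of the tertiary alkoxide at C4 of the beta-chloro enal, while the E geometry of the alkoxide keeps it from closing onto its own methoxy-bearing carbon.

Step 5
Reactants: 9 4-{[(E)-4-(4-methoxy-1-methyl-2-oxo-1,2-dihydroquinolin-3-yl)-2-methylbut-3-en-2-yl]oxy}-1-methyl-2-oxo-1,2-dihydroquinoline-3-carbaldehyde; 10 trimethyl(2-methylallyl)silane
Product: 12 the bis-pyranoquinolone with the complete ring system of the target (Ca R, Cb S, Cc R) and a 2-methylallyl group on Cc, via methoxy ketal 11 (not isolated)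
Conditions: CrCl(C27H29NO2) (10 mol %; trivalent chromium, Schiff-base ligand from 3-(1-adamantyl)-2-hydroxy-5-methylbenzaldehyde and cis-1-amino-2-indanol, the enantiomer that gives R at Ca and S at Cb being chosen by trial), 4 Å MS, CH2Cl2, 23 °C; then 10, TMSOTf (0.3 equiv), −78 to −40 °C
Reagents that add atoms: none
Why: Proposed new method: the chromium-bound formyl group (Cb=O) on quinolone A adds as a heterodienophile across the 1-methoxy diene C4(OMe)=C3–CcH=CaH, two carbons of which are C4 and C3 of quinolone B, in an asynchronous oxa-[4+2] cycloaddition in which the Ca–Cb bond leads and the formyl oxygen then closes onto C4 of quinolone B to give ketal 11. The closest known reactions are the enantioselective hetero-Diels–Alder reaction of aldehydes with 1-alkoxy dienes under tridentate Schiff-base chromium chloride catalysis, intramolecular oxa-Diels–Alder reactions through salicylaldehyde-type aryl ether tethers, and Diels–Alder reactions of 3-vinylcoumarins and 3-vinylindoles as dienes. Ring C closes at the Ca–Cb bond as the tether ring of a type 1 intramolecular cycloaddition, and ring D closes as the six-membered [4+2] ring itself, its last bond being the ether O–C4 bond of quinolone B. The cis fusion at Ca and Cb should follow from the E alkene and the endo transition state enforced by the planar C3=C4–O part of the tether, the absolute sense (R at Ca, S at Cb) from the face of the formyl group left open by the chiral chromium complex, and the ketal carbon, formed suprafacially, is erased again. In the same flask TMSOTf ionises the methoxy ketal to a ring-D oxocarbenium ion (an O-alkylated ortho-quinone methide, as in a Ferrier-type allylic substitution), and the Hosomi–Sakurai nucleophile 10 should attack Cc anti to the neighbouring CMe2 carbon on Ca, which sets R at Cc and restores the aromatic 4-alkoxy-2-quinolone. The step needs attack of Ca on the formyl group to outrun heterolysis of the tertiary allylic O–CMe2 bond; the six-membered closure with its gem-dimethyl group, the alkene without allylic hydrogens (no ene pathway) and the C4 methoxy donor that makes Ca the nucleophilic diene terminus should secure this under the mild chromium catalyst.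

Step 6
Reactants: 12 the 2-methylallyl bis-pyranoquinolone (Ca R, Cb S, Cc R)
Product: 13 CNP0202276.1 (Ca R, Cb S, Cc R)
Conditions: Co(acac)2 (20 mol %), PhSiH3, O2 (1 atm), THF, 23 °C
Reagents that add atoms: dioxygen O=O
Why: Mukaiyama hydration, in which hydrogen atom transfer from a cobalt hydride to the 1,1-disubstituted alkene gives the tertiary radical that is trapped by O2 and reduced to the Markovnikov tertiary alcohol, leaving the three stereocenters untouched.

Compound list

1 | 4-hydroxy-1-methylquinolin-2(1H)-one | Cn1c(=O)cc(O)c2ccccc12 | starting material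
2 | 4-chloro-3-[(dimethyliminio)methyl]-1-methylquinolin-2(1H)-one chloride | Cn1c(=O)c(C=[N+](C)C)c(Cl)c2ccccc12.[Cl-] | intermediate
3 | 4-chloro-1-methyl-2-oxo-1,2-dihydroquinoline-3-carbaldehyde | Cn1c(=O)c(C=O)c(Cl)c2ccccc12 | intermediate
4 | 4-methoxy-1-methylquinolin-2(1H)-one | COc1cc(=O)n(C)c2ccccc12 | starting material
5 | 3-iodo-4-methoxy-1-methylquinolin-2(1H)-one | COc1c(I)c(=O)n(C)c2ccccc12 | intermediate
6 | 2-methylbut-3-en-2-ol | CC(C)(O)C=C | starting material
7 | (E)-3-(3-hydroxy-3-methylbut-1-en-1-yl)-4-methoxy-1-methylquinolin-2(1H)-one | COc1c(/C=C/C(C)(C)O)c(=O)n(C)c2ccccc12 | intermediate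
8 | sodium (E)-4-(4-methoxy-1-methyl-2-oxo-1,2-dihydroquinolin-3-yl)-2-methylbut-3-en-2-olate | COc1c(/C=C/C(C)(C)[O-])c(=O)n(C)c2ccccc12.[Na+] | intermediate
9 | 4-{[(E)-4-(4-methoxy-1-methyl-2-oxo-1,2-dihydroquinolin-3-yl)-2-methylbut-3-en-2-yl]oxy}-1-methyl-2-oxo-1,2-dihydroquinoline-3-carbaldehyde | Cn1c(=O)c(C=O)c(OC(C)(C)/C=C/c2c(OC)c3ccccc3n(C)c2=O)c2ccccc12 | intermediate
10 | trimethyl(2-methylallyl)silane | CC(=C)C[Si](C)(C)C | starting material
11 | methoxy ketal cycloadduct (Ca R, Cb S): rings C and D closed, former C4 of quinolone B an sp3 ketal carbon bearing OCH3 with its aryl carbon cis to the CMe2 carbon, former C3 of quinolone B joined to Cc by an exocyclic double bond | Cn1c(=O)c2c(c3ccccc31)OC(C)(C)[C@H]1[C@@H]2O[C@@]2(OC)c3ccccc3N(C)C(=O)C2=C1 | intermediate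
12 | 2-methylallyl bis-pyranoquinolone (Ca R, Cb S, Cc R): the target with CH2C(CH3)=CH2 on Cc in place of CH2C(CH3)2OH | Cn1c(=O)c2c(c3ccccc31)OC(C)(C)[C@H]1[C@@H]2Oc2c(c(=O)n(C)c3ccccc23)[C@@H]1CC(C)=C | intermediate
13 | CNP0202276.1 (Ca R, Cb S, Cc R) | Cn1c(=O)c2c(c3ccccc31)OC(C)(C)[C@H]1[C@@H]2Oc2c(c(=O)n(C)c3ccccc23)[C@@H]1CC(C)(C)O | target

Total step count: 6. Longest linear sequence: 5 steps (4 → 5 → 7 → 9 → 12 → 13).

Steps most likely to fail

1. Step 5 (Proposed new method). The tertiary allylic ether may ionise at the O–CMe2 bond before Ca reaches the formyl group. The diene may not reach the s-cis conformation because the methoxy group sits on its inner side. The catalyst may discriminate the formyl faces poorly. Fallback by known chemistry, setting out from 1 and coming back at 13: 1 is condensed with 3-methylbut-2-enal (pyridine, 110 °C; Knoevenagel condensation and oxa-6π electrocyclisation) to N-methylflindersine F1. 3-Hydroxy-3-methylbutanal F2, freed from commercial 4,4-dimethoxy-2-methylbutan-2-ol with aqueous oxalic acid, is condensed with a second portion of 1 (ethylenediammonium diacetate, toluene, 80 °C) to 3-(3-hydroxy-3-methylbutylidene)-1-methylquinoline-2,4(1H,3H)-dione F3. This ortho-quinone methide should be intercepted in the flask by the pyran alkene of F1 in a domino Knoevenagel/hetero-Diels–Alder reaction. That reaction closes ring D at the O–Cb and Cc–Ca bonds instead, so it gives up both the two-bond closure of step 5 and catalytic enantiocontrol. Its endo/exo selectivity is not controlled, so chromatography may be needed. It should give racemic material, from which the enantiomer of 13 F4 is removed by preparative HPLC on a chiral stationary phase.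

2. Step 4. The hindered tertiary allylic alkoxide may add reversibly to the formyl group without displacing chloride, and the product ether may ionise on acidic silica. Fallback, setting out from 3 and 5 and coming back at 9: 2-methylbut-3-yn-2-ol and NaH (THF, 0 °C) give the much smaller sodium 2-methylbut-3-yn-2-olate F5, which displaces the chloride of 3 to give 1-methyl-4-[(2-methylbut-3-yn-2-yl)oxy]-2-oxo-1,2-dihydroquinoline-3-carbaldehyde F6. Palladium-catalysed hydrostannation (Bu3SnH, PdCl2(PPh3)2, THF, 0 °C) should add tin to the terminal carbon syn to hydrogen and give 1-methyl-4-{[(E)-2-methyl-4-(tributylstannyl)but-3-en-2-yl]oxy}-2-oxo-1,2-dihydroquinoline-3-carbaldehyde F7. Stille coupling of F7 with iodide 5 (Pd(PPh3)4, CuI, DMF, 50 °C) then gives 9.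

3. Step 6. The tertiary radical may abstract the activated hydrogen at Cb by 1,5-hydrogen transfer instead of being trapped by O2, and the peroxide stage may be reduced incompletely. Fallback, setting out from 9 and coming back at 13: step 5 is run with 2-(trimethylsilyloxy)propene in place of 10, so that the oxocarbenium ion from ketal 11 is captured in a Mukaiyama-type addition. This should give the methyl ketone with CH2C(=O)CH3 on Cc (Ca R, Cb S, Cc R) F8. MeMgBr with CeCl3 (THF, −78 °C) then adds to the ketone and gives 13 by a polar route without radical intermediates.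

Further compounds

F1 | step 5 | N-methylflindersine (2,2,6-trimethyl-2H-pyrano[3,2-c]quinolin-5(6H)-one) | Cn1c(=O)c2c(c3ccccc31)OC(C)(C)C=C2
F2 | step 5 | 3-hydroxy-3-methylbutanal | CC(C)(O)CC=O
F3 | step 5 | 3-(3-hydroxy-3-methylbutylidene)-1-methylquinoline-2,4(1H,3H)-dione | CN1C(=O)C(=CCC(C)(C)O)C(=O)c2ccccc12
F4 | step 5 | enantiomer of 13 (Ca S, Cb R, Cc S) | Cn1c(=O)c2c(c3ccccc31)OC(C)(C)[C@@H]1[C@H]2Oc2c(c(=O)n(C)c3ccccc23)[C@H]1CC(C)(C)O
F5 | step 4 | sodium 2-methylbut-3-yn-2-olate | CC(C)([O-])C#C.[Na+]
F6 | step 4 | 1-methyl-4-[(2-methylbut-3-yn-2-yl)oxy]-2-oxo-1,2-dihydroquinoline-3-carbaldehyde | Cn1c(=O)c(C=O)c(OC(C)(C)C#C)c2ccccc12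
F7 | step 4 | 1-methyl-4-{[(E)-2-methyl-4-(tributylstannyl)but-3-en-2-yl]oxy}-2-oxo-1,2-dihydroquinoline-3-carbaldehyde | Cn1c(=O)c(C=O)c(OC(C)(C)/C=C/[Sn](CCCC)(CCCC)CCCC)c2ccccc12
F8 | step 6 | methyl ketone with CH2C(=O)CH3 on Cc (Ca R, Cb S, Cc R) | Cn1c(=O)c2c(c3ccccc31)OC(C)(C)[C@H]1[C@@H]2Oc2c(c(=O)n(C)c3ccccc23)[C@@H]1CC(C)=O
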